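## The problem

Lehualide K (13) is an achiral, symmetric dimer. Two identical 3,4-dimethoxy-5-methyl-2H-pyran-2-one rings each carry an unbranched ten-carbon chain (C1'–C10') at C6, and the two chains are joined tail to tail by an S–S bond. There is no stereocentre and no ring fusion, so the difficulty is one of substitution pattern and functional-group tolerance. Every ring position is substituted, and C3 and C4 carry adjacent methoxy groups in the 2-pyranone arrangement; a late O-methylation of a 4-hydroxy-2-pyranone can also give the isomeric 2-methoxy-4-pyranone. The chain must sit on C6 and the methyl on C5, two positions that differ only slightly in their surroundings. The ring is a lactone and a vinylogous carbonate: hot hydroxide or alkoxide opens it, and strong nucleophiles can remove or displace its methoxy groups. The S–S bond is cleaved by carbanions, hydrides and phosphines and poisons hydrogenation catalysts, so it should be formed last and under mild conditions. The feature that opens a short route is a mapping onto two simple pieces. C2, C3 and C4 with their oxygens are (Z)-2,3-dimethoxyacrylic acid, whose only vinylic hydrogen (on the future C4) lies cis to the carboxyl group. C5 with its methyl and C6 with C1' are the four carbons of symmetric but-2-yne. Once the ring exists, only the C6 methyl is vinylogous to the C2 carbonyl, and this acidity difference decides where the chain is attached.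

## Retrosynthesis

**S–S bond.** Target 13 is cut at the S–S bond into two molecules of thiol 12, which is carried as its thioacetate 11. The neighbouring option, making the disulfide directly from bromide 10 with an inorganic disulfide, saves a step. It does so at the price of hot, basic sulfide solution on the pyranone and of mono- and trisulfide contaminants that would be nearly inseparable from a lipophilic dimer. Oxidative coupling of a thiol fixes the sulfur count at two and halves the size of the problem. The forward reaction must free the thiol without opening the lactone and must use an oxidant that stops at the disulfide.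

**C10'–S bond.** Thioacetate 11 is cut at C10'–S to the primary bromide 10. This asks only for a substitution by a soft, non-basic sulfur nucleophile and leaves the ring untouched.

**C1'–C2' bond.** Bromide 10 is cut between C1' and C2' to 3,4-dimethoxy-5,6-dimethyl-2H-pyran-2-one (7), as its anion 9, and 1,9-dibromononane (8). Cutting at C6–C1' instead would need a C6-halogenated pyranone and a cross-coupling. Carrying the chain through the ring synthesis would need an unsymmetrical methyl alkyl alkyne, whose two ends a metal can hardly tell apart. The chosen cut turns that regiochemical problem into an acidity difference: C3 has no hydrogen and the C5 methyl anion is only cross-conjugated. The precursor 7 has nine carbons and no chain. The forward reaction must stop at mono-substitution of the dihalide.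

**C4–C5 and C6–O1 bonds (key disconnection).** Pyranone 7 is cut at C4–C5 and C6–O1 to (Z)-2,3-dimethoxyacrylic acid (5) and but-2-yne (6). Against the classical cuts at C3–C4 or O1–C2, which pass through a 4-hydroxy-2-pyranone, this one brings both methoxy groups in before the ring exists, so no O-methylation ambiguity arises. The symmetric alkyne removes any question of orientation. The forward reaction is an oxidative annulation that has to cleave the single vinylic C–H of 5, which the Z geometry places next to the carboxylate.

**Acid 5.** Acid 5 comes from its methyl ester 4 by saponification. Ester 4 is cut at the C2–C3 bond and the enol ether O–CH3 bond to methyl methoxyacetate (1) and methyl formate (2), through the sodium formyl enolate 3. All three carbons and both oxygens come from stock esters. The forward sequence must deliver the geometry with the β-methoxy group anti to the ester, which is the thermodynamically preferred one for β-alkoxyacrylates.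

## Roads not taken

**Alternative 1:** Both C3–C4 bonds are cut, leading back to the bis(enol ester) A1, in which the disulfide and both chains are already in place. In the forward direction, excess LiN(SiMe3)2 at low temperature would convert each methoxyacetyl group into its enolate. Each enolate would attack the methyl ester held cis to it across the enol double bond, a lactone-forming Claisen condensation. Both rings would close to the bis(4-hydroxy-2-pyranone) A2, and twofold O-methylation would give 13.
- Merits: no transition metal, a two-directional ring closure, and a C5/C6 pattern fixed by the β-keto ester skeleton, so the site of the chain is never in question. In this respect it is better than the chosen plan.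
- Weak points: the S–S bond must survive an excess of amide base and two ester enolates, and carbanions sulfenylate on dialkyl disulfides. The enolate of an enol ester can also expel the β-keto ester enolate and form a ketene. A1 needs defined Z enol ester geometry at both ends. A2 must be methylated at O4 and not at O2 on both rings.
- Comparison: the chosen plan sets against the secure chain position of this road that both methoxy groups are present before the ring is made and that the disulfide is formed last. A1 itself would take several steps, so the alternative is not shorter.

**Alternative 2:** The C4–C5 and O1–C2 bonds are cut, giving dimethyl deltate A3 and the pyridinium salt A4. Et3N would convert A4 into its ylide, whose carbon adds to a methoxy-bearing ring carbon of A3. Opening of the strained adduct with loss of pyridine gives an acyl vinyl ketene, which closes through the ketone oxygen by a 6π electrocyclisation to the pyranone A5. Radical anti-Markovnikov addition of thioacetic acid to the terminal alkene of A5 would then give 11 and join the chosen endgame.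
- Merits: the ring and the whole chain arrive in one mild step. The regiochemistry is unambiguous (ylide carbon becomes C5, ketone carbon becomes C6), and there is no alkylation with a dihalide. At the ring-forming stage this road is more convergent than the chosen one.
- Weak points: A3 is not a stock chemical, and its preparation by ring contraction of a four-membered oxocarbon precursor adds several steps. A3 is sensitive to water and nucleophiles. The ylide annulation is established mainly for diaryl cyclopropenones; two donor methoxy groups make the ring carbons less electrophilic and attack at the carbonyl more competitive. A4 needs an α-halogenation next to a ketone that spares a terminal alkene.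
- Comparison: against this convergence the chosen plan sets stock starting materials and a catalytic ring synthesis of an established class, at the cost of a separate chain-attachment step.

**Alternative 3:** The two C5'=C6' bonds of the bis-alkene A8 are cut, leading to two molecules of the hexenyl pyranone A6 and to bis(hex-5-en-1-yl) disulfide A7. In the forward direction the second-generation Grubbs catalyst RuCl2(=CHPh)(PCy3)(H2IMes) would join both ends of A7 to A6 with loss of ethylene. No ring closes, and the two alkenes of A8 must then be saturated to reach 13.
- Merits: the disulfide enters as a robust symmetric piece, no nucleophilic sulfur meets the pyranone, and A6 would come from 7 with a monofunctional bromoalkene, so twofold alkylation cannot occur. In these respects it is as good as or better than the chosen endgame.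
- Weak points: it offers no ring synthesis, since A6 still needs 7 and the lateral alkylation. Two cross-metatheses between unbiased terminal alkenes must succeed on one molecule, which gives homodimers and mono-coupled material beside A8. The disulfide is a donor ligand for the ruthenium carbene. The final reduction cannot use a heterogeneous catalyst because sulfur poisons it and the S–S bond is open to hydrogenolysis.
- Comparison: after 7 both roads need three steps. The chosen plan sets three substitutions or oxidations, each with one expected product, against a statistical coupling followed by a restricted reduction.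

Key step: step 3

Assumption: the target is taken as the achiral disulfide drawn, so no stereocentre has to be set and the only stereochemical element of the route is the alkene geometry of 3, 4 and 5; chain carbons are numbered C1' (on C6) to C10' (on sulfur).

## Route

Step 1
Reactants: 1 methyl methoxyacetate; 2 methyl formate
Product: 4 methyl (2Z)-2,3-dimethoxyprop-2-enoate, via sodium formyl enolate 3 (not isolated)
Conditions: NaOMe, THF, 0 °C to rt; concentrate; Me2SO4, DMF, 0 °C to rt
Reagents that add atoms: dimethyl sulfate, COS(=O)(=O)OC
Why: Crossed Claisen condensation: methyl formate has no α-hydrogen and is the more electrophilic ester, so the enolate of 1 is formylated and the product is held as its stabilised sodium enolate 3. O-methylation of such formyl ester enolates with a hard methylating agent in a dipolar aprotic solvent is the standard entry to β-methoxyacrylates, α-oxygenated ones included, and the isomer with the β-methoxy group anti to the ester (Z here) is the thermodynamically preferred one.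

Step 2
Reactants: 4 methyl (2Z)-2,3-dimethoxyprop-2-enoate
Product: 5 (2Z)-2,3-dimethoxyprop-2-enoic acid
Conditions: LiOH·H2O, THF/H2O, 0 °C to rt; then 1 M HCl to pH 3, 0 °C, extraction
Reagents that add atoms: lithium hydroxide LiOH, [Li+].[OH-]
Why: Saponification of a methyl ester; the carboxylate formed is inert to further hydroxide, and β-alkoxyacrylic acids are isolable when the acidification is cold and brief, because only prolonged aqueous acid hydrolyses the enol ether. The alkene geometry is not touched.

Step 3
Reactants: 5 (2Z)-2,3-dimethoxyprop-2-enoic acid; 6 but-2-yne
Product: 7 3,4-dimethoxy-5,6-dimethyl-2H-pyran-2-one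
Conditions: [(C5Me5)RhCl2]2 (2.5 mol %), anhydrous Cu(OAc)2 (2.1 equiv), but-2-yne (3 equiv), DMF, 100 °C, sealed tube
Reagents that add atoms: none
Why: The step belongs to the established class of carboxylate-directed oxidative annulations of acrylic acids with internal alkynes to 2-pyranones, run with pentamethylcyclopentadienyl complexes of trivalent rhodium or arene complexes of divalent ruthenium and a copper or silver oxidant. Acetate exchange binds 5 as its carboxylate, and concerted metalation-deprotonation cleaves the one vinylic C–H, at C4, which the Z geometry holds cis to the carboxylate, giving a five-membered rhodacycle. But-2-yne coordinates and inserts into the Rh–C4 bond, which forms C4–C5 and widens the metallacycle to seven members. C–O reductive elimination then forms C6–O1, so the ring is closed at the metal in a formal [4+2] oxidative annulation and not by attack of a free carboxylate on an alkyne, and no exo/endo question arises. The monovalent rhodium released is returned to the trivalent state by two equivalents of Cu(OAc)2. No stereocentre is formed. The step needs site selectivity in the C–H cleavage and a defined alkyne orientation: the first is secured because 5 has a single vinylic hydrogen and it lies syn to the directing group, and the second cannot arise with a symmetric alkyne. The electron-rich β-methoxy carbon should favour the electrophilic metalation, and the sealed vessel keeps the volatile alkyne (b.p. 27 °C) in solution.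

Step 4
Reactants: 7 3,4-dimethoxy-5,6-dimethyl-2H-pyran-2-one; 8 1,9-dibromononane
Product: 10 6-(10-bromodecyl)-3,4-dimethoxy-5-methyl-2H-pyran-2-one, via lithium trienolate 9 (not isolated)
Conditions: LiN(SiMe3)2, THF, −78 °C; then added to 8 (4 equiv), DMPU, THF, −78 to 0 °C
Reagents that add atoms: none
Why: Lateral (vinylogous) deprotonation of a 6-methyl-2-pyranone by a hindered amide base gives trienolate 9. This is the only anion expected, because C3 has no hydrogen and a C5 methyl anion would be cross-conjugated and not stabilised by the C2 carbonyl. SN2 alkylation at the exocyclic carbon restores the pyranone, and inverse addition to an excess of the symmetric dihalide should hold back substitution at both ends.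

Step 5
Reactants: 10 6-(10-bromodecyl)-3,4-dimethoxy-5-methyl-2H-pyran-2-one
Product: 11 S-[10-(3,4-dimethoxy-5-methyl-2-oxo-2H-pyran-6-yl)decyl] ethanethioate
Conditions: KSAc, DMF, rt
Reagents that add atoms: potassium thioacetate KSAc, CC(=O)[S-].[K+]
Why: SN2 displacement of a primary bromide by thioacetate, a soft and weakly basic nucleophile that should leave the lactone and the enol ether methoxy groups alone; the acetyl group keeps sulfur from a second alkylation.

Step 6
Reactants: 11 S-[10-(3,4-dimethoxy-5-methyl-2-oxo-2H-pyran-6-yl)decyl] ethanethioate (two molecules)
Product: 13 lehualide K, 6,6'-[disulfanediylbis(decane-10,1-diyl)]bis(3,4-dimethoxy-5-methyl-2H-pyran-2-one), via thiol 12 (not isolated)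
Conditions: K2CO3, degassed MeOH/THF, 0 °C; then I2 (0.55 equiv), 0 °C
Reagents that add atoms: none
Why: Base-mediated methanolysis (transesterification) of the thioester should free thiol 12 at 0 °C much faster than methoxide attacks the vinylogous carbonate of the ring. Oxidative coupling of two thiols with iodine forms the S–S bond and cannot give any sulfur count other than two.

## Compound list

1 | methyl methoxyacetate | COCC(=O)OC | starting material
2 | methyl formate | COC=O | starting material
3 | sodium (1Z)-2,3-dimethoxy-3-oxoprop-1-en-1-olate (sodium formyl enolate) | [Na+].[O-]/C=C(\OC)C(=O)OC | intermediate (not isolated)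
4 | methyl (2Z)-2,3-dimethoxyprop-2-enoate | CO/C=C(\OC)C(=O)OC | intermediate
5 | (2Z)-2,3-dimethoxyprop-2-enoic acid | CO/C=C(\OC)C(=O)O | intermediate
6 | but-2-yne | CC#CC | starting material
7 | 3,4-dimethoxy-5,6-dimethyl-2H-pyran-2-one | COc1c(C)c(C)oc(=O)c1OC | intermediate
8 | 1,9-dibromononane | BrCCCCCCCCCBr | starting material
9 | lithium 3,4-dimethoxy-5-methyl-6-methylidene-6H-pyran-2-olate (lithium trienolate) | [Li+].[O-]C1=C(OC)C(OC)=C(C)C(=C)O1 | intermediate (not isolated)
10 | 6-(10-bromodecyl)-3,4-dimethoxy-5-methyl-2H-pyran-2-one | COc1c(C)c(CCCCCCCCCCBr)oc(=O)c1OC | intermediate
11 | S-[10-(3,4-dimethoxy-5-methyl-2-oxo-2H-pyran-6-yl)decyl] ethanethioate | COc1c(C)c(CCCCCCCCCCSC(C)=O)oc(=O)c1OC | intermediate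
12 | 3,4-dimethoxy-5-methyl-6-(10-sulfanyldecyl)-2H-pyran-2-one | COc1c(C)c(CCCCCCCCCCS)oc(=O)c1OC | intermediate (not isolated)
13 | lehualide K, 6,6'-[disulfanediylbis(decane-10,1-diyl)]bis(3,4-dimethoxy-5-methyl-2H-pyran-2-one) | COc1c(C)c(CCCCCCCCCCSSCCCCCCCCCCc2oc(=O)c(OC)c(OC)c2C)oc(=O)c1OC | target

## Step count and risks

Total steps: 6. Longest linear sequence: 6 steps (1 to 13); compounds 2, 6 and 8 enter as stock reagents.

**Step 3 (key step).** The acid may be consumed unproductively at 100 °C: thermal Z-to-E isomerisation would remove the syn hydrogen, and the acetic acid and copper salts formed could cleave the enol ether or cause protodecarboxylation. The α-methoxy carboxylate could also chelate rhodium and slow the metalation, and the volatile alkyne could escape the liquid phase. The fallback builds the ring by polyketide-type condensation instead of C–H activation. It sets out from 1 and returns at 7.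
- The lithium enolate of 1 (LiN(i-Pr)2, THF, −78 °C) is acylated with propanoyl chloride to methyl 2-methoxy-3-oxopentanoate F1.
- The dianion of F1 (NaH, then n-BuLi, THF, 0 °C) is acetylated at C4 with N-methoxy-N-methylacetamide to methyl 2-methoxy-4-methyl-3,5-dioxohexanoate F2.
- DBU in warm toluene closes F2, with loss of methanol, to 4-hydroxy-3-methoxy-5,6-dimethyl-2H-pyran-2-one F3.
- O-methylation of F3 with Me2SO4 and K2CO3 in acetone, conditions that favour the 4-methoxy-2-pyranone over the 2-methoxy-4-pyranone, gives 7.

**Step 4.** Substitution of an unactivated primary bromide by the delocalised anion may be slow. That would leave time for proton transfer between product and anion, for a second alkylation at C1', and for reaction of both ends of the dihalide. The fallback replaces the SN2 reaction by a carbonyl addition. It sets out from 7, through its anion 9, and returns at 10.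
- Anion 9 is added at −78 °C to 9-bromononanal F4, made by Dess–Martin oxidation of commercial 9-bromononan-1-ol, giving racemic 6-(10-bromo-2-hydroxydecyl)-3,4-dimethoxy-5-methyl-2H-pyran-2-one F5.
- MsCl and Et3N convert F5 into its methanesulfonate, 1-bromo-10-(3,4-dimethoxy-5-methyl-2-oxo-2H-pyran-6-yl)decan-9-yl methanesulfonate F6.
- DBU eliminates methanesulfonic acid from F6 to the conjugated alkene 6-[(1E)-10-bromodec-1-en-1-yl]-3,4-dimethoxy-5-methyl-2H-pyran-2-one F7.
- Diimide (TsNHNH2, NaOAc, aqueous DME, heat) should saturate the disubstituted side-chain alkene of F7 and spare the tetrasubstituted ring double bonds and the C–Br bond, giving 10.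

**Step 6.** During the deacetylation, methoxide may open the lactone or exchange the C4 methoxy group by addition–elimination. The thiolate may also add to the ring of a second molecule before it is oxidised. The fallback avoids base and free thiolate. It sets out from 10, bypasses 11 and 12, and returns at 13. Bromide 10 is heated with Na2S2O3 in aqueous ethanol to the Bunte salt sodium S-[10-(3,4-dimethoxy-5-methyl-2-oxo-2H-pyran-6-yl)decyl] thiosulfate F8. Iodine in aqueous ethanol then converts F8 into the disulfide 13 with loss of hydrogensulfate.

**Step 1.** The ambident enolate 3 may be methylated on carbon instead of oxygen, 1 may condense with itself, and the enol ether may form as a mixture of geometric isomers. The fallback replaces the enolate O-alkylation by acetal formation and elimination. It sets out from 3 and returns at 4. Crude 3 is taken up in methanol with HCl and HC(OMe)3 to give methyl 2,3,3-trimethoxypropanoate F9. Heating F9 with catalytic TsOH while methanol distils off eliminates one methanol and should give 4 as the thermodynamically preferred isomer.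

## Further compounds

F1 | step 3 | methyl 2-methoxy-3-oxopentanoate | CCC(=O)C(OC)C(=O)OC
F2 | step 3 | methyl 2-methoxy-4-methyl-3,5-dioxohexanoate | COC(=O)C(OC)C(=O)C(C)C(C)=O
F3 | step 3 | 4-hydroxy-3-methoxy-5,6-dimethyl-2H-pyran-2-one | COc1c(O)c(C)c(C)oc1=O
F4 | step 4 | 9-bromononanal | O=CCCCCCCCCBr
F5 | step 4 | 6-(10-bromo-2-hydroxydecyl)-3,4-dimethoxy-5-methyl-2H-pyran-2-one (racemic) | COc1c(C)c(CC(O)CCCCCCCCBr)oc(=O)c1OC
F6 | step 4 | 1-bromo-10-(3,4-dimethoxy-5-methyl-2-oxo-2H-pyran-6-yl)decan-9-yl methanesulfonate (racemic) | COc1c(C)c(CC(OS(C)(=O)=O)CCCCCCCCBr)oc(=O)c1OC
F7 | step 4 | 6-[(1E)-10-bromodec-1-en-1-yl]-3,4-dimethoxy-5-methyl-2H-pyran-2-one | COc1c(C)c(/C=C/CCCCCCCCBr)oc(=O)c1OC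
F8 | step 6 | sodium S-[10-(3,4-dimethoxy-5-methyl-2-oxo-2H-pyran-6-yl)decyl] thiosulfate | COc1c(C)c(CCCCCCCCCCSS(=O)(=O)[O-])oc(=O)c1OC.[Na+]
F9 | step 1 | methyl 2,3,3-trimethoxypropanoate | COC(OC)C(OC)C(=O)OC
A1 | alternative 1 | dimethyl (2Z,2'Z)-13,13'-disulfanediylbis{3-[(methoxyacetyl)oxy]-2-methyltridec-2-enoate} | COCC(=O)O/C(CCCCCCCCCCSSCCCCCCCCCC/C(OC(=O)COC)=C(/C(=O)OC)C)=C(/C)C(=O)OC
A2 | alternative 1 | 6,6'-[disulfanediylbis(decane-10,1-diyl)]bis(4-hydroxy-3-methoxy-5-methyl-2H-pyran-2-one) | COc1c(O)c(C)c(CCCCCCCCCCSSCCCCCCCCCCc2oc(=O)c(OC)c(O)c2C)oc1=O
A3 | alternative 2 | dimethyl deltate (2,3-dimethoxycycloprop-2-en-1-one) | COC1=C(OC)C1=O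
A4 | alternative 2 | 1-(3-oxotridec-12-en-2-yl)pyridinium bromide | CC(C(=O)CCCCCCCCC=C)[n+]1ccccc1.[Br-]
A5 | alternative 2 | 6-(dec-9-en-1-yl)-3,4-dimethoxy-5-methyl-2H-pyran-2-one | COc1c(C)c(CCCCCCCCC=C)oc(=O)c1OC
A6 | alternative 3 | 6-(hex-5-en-1-yl)-3,4-dimethoxy-5-methyl-2H-pyran-2-one | COc1c(C)c(CCCCC=C)oc(=O)c1OC
A7 | alternative 3 | bis(hex-5-en-1-yl) disulfide | C=CCCCCSSCCCCC=C
A8 | alternative 3 | 6,6'-{disulfanediylbis[(5E)-dec-5-ene-10,1-diyl]}bis(3,4-dimethoxy-5-methyl-2H-pyran-2-one) | COc1c(C)c(CCCC/C=C/CCCCSSCCCC/C=C/CCCCc2oc(=O)c(OC)c(OC)c2C)oc(=O)c1OC
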